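## Retrosynthetic overview

- **Late stage:** the C19 acid is traced back to a C19 primary alcohol and the C15 acetate to an allylic alcohol, which gives labda-8(17),13E-diene-15,19-diol. This diol comes from double reduction of a 15,19-diester. Its C13=C14 bond arises by Horner–Wadsworth–Emmons olefination of a C13 methyl ketone, and its C3 methylene by deoxygenation of a C3 ketone.
- **Key disconnection:** C4–C5 and C10–C9 are cut together, which unfolds the bicyclic 3,13-diketone to an acyclic E,E-diene 2-methyl-3-oxo ester. In the forward direction ring A closes first, ring B second, and C8=C17 forms last.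
- **Feature that carries the strategy:** quaternary C4 (equatorial C18 methyl, axial C19 carboxyl) adjoins the ring-forming bonds C4–C5 and C10–C9 of trans-fused rings A and B, with the C8=C17 exocyclic methylene at the far end of ring B. This pattern is what a C4 keto ester radical cascade ended by copper-mediated hydrogen loss leaves behind.
- **Acyclic precursor:** it is cut at C1–C2 into a 2-methylacetoacetate dianion and a terminal E-allylic bromide made from geranylacetone, with C13 masked as a dioxolane.
- **Absolute configuration:** it rests on a (−)-8-phenylmenthyl ester at C19, which is recovered at the reduction stage.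

Key step: step 6

Assumption: geranylacetone is used as the pure 5E isomer, and the (−)-8-phenylmenthyl ester is taken to expose the Re face of the C4 radical, as in the related cyclizations to the podocarpane series; if the sense proved opposite, the enantiomeric auxiliary would be used in the same route.

## Route

Step 1
Reactants: 1 (E)-geranylacetone
Product: 2 geranylacetone ethylene ketal
Conditions: ethylene glycol, PPTS (cat.), toluene, reflux, Dean–Stark trap
Reagents that add atoms: ethylene glycol, OCCO
Why: Acid-catalysed ketalization with azeotropic removal of water masks the C13 ketone against the strong bases of step 5, and the mild catalyst leaves both trisubstituted alkenes and the E geometry untouched.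

Step 2
Reactants: 2 geranylacetone ethylene ketal
Product: 3 (2E,6E)-2,6-dimethyl-9-(2-methyl-1,3-dioxolan-2-yl)nona-2,6-dien-1-ol
Conditions: SeO2 (cat.), t-BuOOH (decane solution), CH2Cl2, 0 °C to rt, stopped before full conversion
Reagents that add atoms: tert-butyl hydroperoxide, CC(C)(C)OO; selenium dioxide (oxygen carrier), O=[Se]=O
Why: The Riley allylic oxidation (ene reaction, then [2,3]-sigmatropic shift) prefers the more accessible terminal isopropylidene unit and oxidises the methyl group trans to the chain, so the E-allylic alcohol should form with the new CH2OH as future C1 and the remaining methyl as future C20.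

Step 3
Reactants: 3 (2E,6E)-allylic alcohol
Product: 4 2-[(3E,7E)-9-bromo-4,8-dimethylnona-3,7-dien-1-yl]-2-methyl-1,3-dioxolane
Conditions: CBr4, PPh3, CH2Cl2, −20 to 0 °C
Reagents that add atoms: carbon tetrabromide, BrC(Br)(Br)Br
Why: In the Appel reaction bromide displaces the alkoxyphosphonium group by SN2 under nearly neutral conditions, which keeps both alkene geometries and the dioxolane.

Step 4
Reactants: 5 (−)-8-phenylmenthol; 6 ethyl 2-methylacetoacetate
Product: 7 (−)-8-phenylmenthyl 2-methyl-3-oxobutanoate (epimers at the α-carbon)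
Conditions: DMAP (0.3 equiv), excess 6, toluene, reflux, ethanol distilled off
Reagents that add atoms: none
Why: DMAP-catalysed transesterification of an enolisable β-keto ester runs through the acylketene and therefore accepts the hindered secondary alcohol, and the epimeric α-carbon does not matter because it becomes a planar radical in step 6.

Step 5
Reactants: 7 (−)-8-phenylmenthyl 2-methyl-3-oxobutanoate; 4 allylic bromide
Product: 9 (−)-8-phenylmenthyl (6E,10E)-2,6,10-trimethyl-13-(2-methyl-1,3-dioxolan-2-yl)-3-oxotrideca-6,10-dienoate, via sodium lithium dianion 8 (not isolated)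
Conditions: NaH, THF, 0 °C; n-BuLi, 0 °C; then 4, 0 °C to rt; aq. NH4Cl
Reagents that add atoms: none
Why: In this γ-alkylation of a β-keto ester dianion the more reactive terminal carbanion (future C2) displaces the primary allylic bromide by SN2, which forms C1–C2 without disturbing either E-alkene.

Step 6
Reactants: 9 linear diene keto ester
Product: 11 (−)-8-phenylmenthyl 3,13-dioxo-14,15-dinorlabd-8(17)-en-19-oate, via bicyclic 13-ketal 10 (not isolated)
Conditions: Mn(OAc)3·2H2O (2.2 equiv), Cu(OAc)2·H2O (1 equiv), degassed AcOH, rt; then H2O added (AcOH–H2O 4:1 v/v), 40 °C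
Reagents that add atoms: water, O
Why: Mn(OAc)3 enolises the 2-methyl-3-oxo ester and oxidises it by one electron to the electrophilic tertiary C4 radical, which closes ring A by 6-endo-trig addition to C5 of the C5=C10 alkene; the tertiary C10 radical then closes ring B by 6-endo-trig addition to C9 of the C8=C9 alkene, and the tertiary C8 radical is captured by Cu(OAc)2 and loses a C17 hydrogen by oxidative elimination, the monovalent copper being reoxidised by the second equivalent of Mn(OAc)3. The closest known reaction type is the Mn(OAc)3/Cu(OAc)2 oxidative free-radical polyene cyclization of 2-substituted acetoacetates, which is also established for 8-phenylmenthyl esters that give trans-fused products bearing an axial C4 ester. The relative configuration follows from a chair-chair transition state in which each E-alkene undergoes anti addition, so that 5-H and 9-H lie trans to the C10 methyl, C11 is equatorial, and the C4 ester takes the axial position cis to C20 while the C18 methyl is equatorial. The absolute configuration comes from the auxiliary: with the ester s-cis (carbinol C–H eclipsing C=O) and C3 held cis to the ester carbonyl, the phenyl ring covers the Si face of the planar C4 radical and C5 bonds to the Re face, which fixes C4 and, through the folding, C5, C10 and C9. The step needs chemoselective oxidation (only the β-keto ester is oxidised at room temperature, not a simple ketone or ketal), a stop after two rings (C13 carries no alkene) and elimination toward C17 (the organocopper intermediate takes the most accessible methyl hydrogen rather than 7-H or 9-H). Dilution with water then hydrolyses the dioxolane of 10 in the same flask, because aqueous acetic acid is too weak to shift the 8(17)-alkene or to epimerise any centre.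

Step 7
Reactants: 11 bicyclic 3,13-diketone; 12 triethyl phosphonoacetate
Product: 14 15-ethyl 19-[(−)-8-phenylmenthyl] 3-oxolabda-8(17),13E-diene-15,19-dioate, via sodium phosphonate carbanion 13 (not isolated)
Conditions: 12, NaH (slightly less than 12), THF, 0 °C; then 11, 0 °C to rt; chromatographic removal of the 13Z isomer
Reagents that add atoms: none
Why: In the Horner–Wadsworth–Emmons olefination the stabilised carbanion adds only to the open C13 methyl ketone, because the C3 ketone is flanked by quaternary C4 and screened by the axial ester, and the reversible addition step favours the 13E-enoate.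

Step 8
Reactants: 14 3-oxo diester
Product: 15 15-ethyl 19-[(−)-8-phenylmenthyl] 3β-hydroxylabda-8(17),13E-diene-15,19-dioate
Conditions: NaBH4, EtOH, 0 °C
Reagents that add atoms: none
Why: In this borohydride ketone reduction hydride reaches C3 from the α face, away from the axial C19 ester and the C20 methyl, so the equatorial 3β-alcohol should form (a centre erased in step 10), while the enoate and the hindered ester are inert to NaBH4.

Step 9
Reactants: 15 3β-alcohol
Product: 16 3β-O-(phenoxythiocarbonyl) derivative of 15
Conditions: PhOC(S)Cl, pyridine, DMAP (cat.), CH2Cl2, 0 °C to rt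
Reagents that add atoms: O-phenyl chlorothionoformate, ClC(=S)Oc1ccccc1
Why: Amine-mediated thioacylation of the equatorial alcohol never forms a free alkoxide, so retro-aldol cleavage of the C3–C4 bond of this β-hydroxy ester is avoided.

Step 10
Reactants: 16 phenyl thionocarbonate
Product: 17 15-ethyl 19-[(−)-8-phenylmenthyl] labda-8(17),13E-diene-15,19-dioate
Conditions: Bu3SnH, AIBN (cat.), toluene, 90 °C
Reagents that add atoms: none
Why: In the Barton–McCombie deoxygenation the stannyl radical adds to C=S, the secondary C3 radical is released and takes hydrogen from Bu3SnH, and both alkenes lie too far across the rigid decalin to trap that radical.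

Step 11
Reactants: 17 3-deoxy diester
Product: 18 labda-8(17),13E-diene-15,19-diol
Conditions: LiAlH4 (excess), THF, 0 °C, then reflux; aq. NaOH work-up; 5 recovered by chromatography
Reagents that add atoms: none
Why: In this hydride reduction of esters the β,β-disubstituted enoate is reduced 1,2 to the allylic alcohol at 0 °C, heating then brings the shielded axial C19 ester to the neopentyl alcohol with release of the auxiliary, and no stereocentre is touched.

Step 12
Reactants: 18 15,19-diol
Product: 19 15-acetoxylabda-8(17),13E-dien-19-ol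
Conditions: Ac2O (1.05 equiv), pyridine, CH2Cl2, −20 to 0 °C
Reagents that add atoms: acetic anhydride, CC(=O)OC(C)=O
Why: In this chemoselective acylation the open primary allylic C15 hydroxyl reacts much faster than the axial neopentyl C19 hydroxyl, which is crowded by C4 and the 1,3-diaxial C20 methyl.

Step 13
Reactants: 19 15-acetoxy-19-ol
Product: 20 15-acetoxylabda-8(17),13E-dien-19-al
Conditions: Dess–Martin periodinane, CH2Cl2, rt
Reagents that add atoms: none
Why: The Dess–Martin oxidation converts hindered primary alcohols into aldehydes under nearly neutral conditions that spare the allylic acetate and both alkenes, and the aldehyde cannot epimerise because C4 is quaternary.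

Step 14
Reactants: 20 C19 aldehyde
Product: 21 15-acetoxyisocupressic acid
Conditions: NaClO2, NaH2PO4, 2-methyl-2-butene (large excess), t-BuOH–H2O, rt
Reagents that add atoms: sodium chlorite NaClO2, [Na+].[O-]Cl=O
Why: The Pinnick oxidation converts the aldehyde into the acid through its chlorous acid adduct at mildly acidic pH, which the acetate tolerates, while the sacrificial alkene removes hypochlorous acid before it can attack C8=C17 or C13=C14.

## Compound list

1 | (E)-geranylacetone, (5E)-6,10-dimethylundeca-5,9-dien-2-one | CC(=O)CC/C=C(\C)CCC=C(C)C | starting material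
2 | 2-[(3E)-4,8-dimethylnona-3,7-dien-1-yl]-2-methyl-1,3-dioxolane | CC(C)=CCC/C(C)=C/CCC1(C)OCCO1 | intermediate
3 | (2E,6E)-2,6-dimethyl-9-(2-methyl-1,3-dioxolan-2-yl)nona-2,6-dien-1-ol | OC/C(C)=C/CC/C(C)=C/CCC1(C)OCCO1 | intermediate
4 | 2-[(3E,7E)-9-bromo-4,8-dimethylnona-3,7-dien-1-yl]-2-methyl-1,3-dioxolane | BrC/C(C)=C/CC/C(C)=C/CCC1(C)OCCO1 | intermediate
5 | (−)-8-phenylmenthol, (1R,2S,5R) | CC(C)(c1ccccc1)[C@@H]1CC[C@@H](C)C[C@H]1O | starting material
6 | ethyl 2-methylacetoacetate | CCOC(=O)C(C)C(C)=O | starting material
7 | (−)-8-phenylmenthyl 2-methyl-3-oxobutanoate (α-epimers) | CC(C)(c1ccccc1)[C@@H]1CC[C@@H](C)C[C@H]1OC(=O)C(C)C(C)=O | intermediate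
8 | sodium lithium dianion of 7 (not isolated) | [Na+].[Li+].C=C([O-])C(C)=C([O-])O[C@@H]1C[C@H](C)CC[C@H]1C(C)(C)c1ccccc1 | intermediate
9 | (−)-8-phenylmenthyl (6E,10E)-2,6,10-trimethyl-13-(2-methyl-1,3-dioxolan-2-yl)-3-oxotrideca-6,10-dienoate (α-epimers) | CC(C)(c1ccccc1)[C@@H]1CC[C@@H](C)C[C@H]1OC(=O)C(C)C(=O)CC/C(C)=C/CC/C(C)=C/CCC1(C)OCCO1 | intermediate
10 | (−)-8-phenylmenthyl 13,13-ethylenedioxy-3-oxo-14,15-dinorlabd-8(17)-en-19-oate (not isolated) | C=C1CC[C@@H]2[C@](C)(CCC(=O)[C@]2(C)C(=O)O[C@@H]3C[C@H](C)CC[C@H]3C(C)(C)c3ccccc3)[C@H]1CCC4(C)OCCO4 | intermediate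
11 | (−)-8-phenylmenthyl 3,13-dioxo-14,15-dinorlabd-8(17)-en-19-oate | C=C1CC[C@@H]2[C@](C)(CCC(=O)[C@]2(C)C(=O)O[C@@H]3C[C@H](C)CC[C@H]3C(C)(C)c3ccccc3)[C@H]1CCC(C)=O | intermediate
12 | triethyl phosphonoacetate | CCOC(=O)CP(=O)(OCC)OCC | starting material
13 | sodium salt of triethyl phosphonoacetate (not isolated) | [Na+].CCOC(=O)[CH-]P(=O)(OCC)OCC | intermediate
14 | 15-ethyl 19-[(−)-8-phenylmenthyl] 3-oxolabda-8(17),13E-diene-15,19-dioate | C=C1CC[C@@H]2[C@](C)(CCC(=O)[C@]2(C)C(=O)O[C@@H]3C[C@H](C)CC[C@H]3C(C)(C)c3ccccc3)[C@H]1CC/C(C)=C/C(=O)OCC | intermediate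
15 | 15-ethyl 19-[(−)-8-phenylmenthyl] 3β-hydroxylabda-8(17),13E-diene-15,19-dioate | C=C1CC[C@@H]2[C@](C)(CC[C@H](O)[C@]2(C)C(=O)O[C@@H]3C[C@H](C)CC[C@H]3C(C)(C)c3ccccc3)[C@H]1CC/C(C)=C/C(=O)OCC | intermediate
16 | 3β-O-(phenoxythiocarbonyl) derivative of 15 | C=C1CC[C@@H]2[C@](C)(CC[C@H](OC(=S)Oc4ccccc4)[C@]2(C)C(=O)O[C@@H]3C[C@H](C)CC[C@H]3C(C)(C)c3ccccc3)[C@H]1CC/C(C)=C/C(=O)OCC | intermediate
17 | 15-ethyl 19-[(−)-8-phenylmenthyl] labda-8(17),13E-diene-15,19-dioate | C=C1CC[C@@H]2[C@](C)(CCC[C@]2(C)C(=O)O[C@@H]3C[C@H](C)CC[C@H]3C(C)(C)c3ccccc3)[C@H]1CC/C(C)=C/C(=O)OCC | intermediate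
18 | labda-8(17),13E-diene-15,19-diol | C=C1CC[C@@H]2[C@](C)(CCC[C@]2(C)CO)[C@H]1CC/C(C)=C/CO | intermediate
19 | 15-acetoxylabda-8(17),13E-dien-19-ol | C=C1CC[C@@H]2[C@](C)(CCC[C@]2(C)CO)[C@H]1CC/C(C)=C/COC(C)=O | intermediate
20 | 15-acetoxylabda-8(17),13E-dien-19-al | C=C1CC[C@@H]2[C@](C)(CCC[C@]2(C)C=O)[C@H]1CC/C(C)=C/COC(C)=O | intermediate
21 | 15-acetoxyisocupressic acid | C=C1CC[C@@H]2[C@](C)(CCC[C@]2(C)C(=O)O)[C@H]1CC/C(C)=C/COC(C)=O | target

## Step count and risks

Total step count: 14. Longest linear sequence: 13 steps (steps 1–3 and 5–14, from 1 to 21).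

**Step 6.**
- **Risk:** The tertiary C8 radical may be over-oxidised to the cation. That would scatter the alkene position and allow capture by acetate or by the oxygen atoms of the side chain. Incomplete shielding of one radical face would add a diastereomer separation.
- **Fallback (from 9, back at 10):** The oxidative termination is replaced by a group-transfer cascade.
  - Selenenylation of the sodium enolate of 9 (NaH, PhSeCl, THF, 0 °C) should give the 2-methyl-2-(phenylselanyl)-3-oxo ester F1.
  - Photolysis of F1 in benzene breaks the weak C4–Se bond, and the same C4 radical passes through the same two 6-endo closures under the same auxiliary control.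
  - The C8 radical then abstracts the phenylselanyl group from another molecule of F1. This gives the bicyclic C8 tertiary phenyl selenide F2 with no cation-forming oxidant present.
  - Oxidation (H2O2, pyridine, CH2Cl2, 0 °C) and selenoxide syn elimination should give 10. In the rigid trans-decalin the elimination finds a syn-periplanar hydrogen most easily on the freely rotating C17 methyl.
  - Ketal 10 is hydrolysed to 11 in aqueous acetic acid as in step 6.

**Step 11.**
- **Risk:** Hydride delivery to the C19 carbonyl is slowed by quaternary C4, the 1,3-diaxial C20 methyl and the bulky alkoxy group. The forcing conditions then needed expose the C13 alkene, by that point part of an allylic aluminium alkoxide, to conjugate or alkoxide-directed hydride addition.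
- **Fallback (from 17, back at 18):** The two esters are reduced in separate operations.
  - DIBAL-H (CH2Cl2, −78 °C) should reduce only the enoate, giving the 15-hydroxy 19-(8-phenylmenthyl) ester F3.
  - Silylation (TBSCl, imidazole, DMF) gives the 15-silyl ether F4, which has no alkoxide to direct hydride to the alkene.
  - Prolonged LiAlH4 reduction in refluxing THF then cleaves the hindered ester to the 15-silyloxy-19-ol F5, with recovery of 5.
  - Bu4NF in THF returns the diol 18.

**Step 2.**
- **Risk:** The two trisubstituted alkenes are of similar electron density, so oxidation at the inner alkene and over-oxidation to the enal may consume material.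
- **Fallback (from 2, back at 3):** The E-allylic alcohol is built by cleavage and olefination instead of C–H oxidation.
  - NBS in aqueous THF at 0 °C favours the terminal alkene and should give the bromohydrin F6.
  - K2CO3 in MeOH closes F6 to the terminal epoxide F7.
  - Short exposure to H5IO6 (THF–Et2O, 0 °C) cleaves F7 to the aldehyde F8.
  - The stabilised ylide Ph3P=C(CH3)CO2Et (CH2Cl2, rt) converts F8 E-selectively into the enoate F9.
  - DIBAL-H (CH2Cl2, −78 °C) reduces F9 to 3.

## Further compounds

F1 | step 6 | (−)-8-phenylmenthyl (6E,10E)-2,6,10-trimethyl-13-(2-methyl-1,3-dioxolan-2-yl)-3-oxo-2-(phenylselanyl)trideca-6,10-dienoate (α-epimers) | CC(C)(c1ccccc1)[C@@H]1CC[C@@H](C)C[C@H]1OC(=O)C(C)([Se]c1ccccc1)C(=O)CC/C(C)=C/CC/C(C)=C/CCC1(C)OCCO1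
F2 | step 6 | (−)-8-phenylmenthyl 13,13-ethylenedioxy-3-oxo-8-(phenylselanyl)-14,15-dinorlabdan-19-oate (C8 epimers) | CC1([Se]c5ccccc5)CC[C@@H]2[C@](C)(CCC(=O)[C@]2(C)C(=O)O[C@@H]3C[C@H](C)CC[C@H]3C(C)(C)c3ccccc3)[C@H]1CCC4(C)OCCO4
F3 | step 11 | (−)-8-phenylmenthyl 15-hydroxylabda-8(17),13E-dien-19-oate | C=C1CC[C@@H]2[C@](C)(CCC[C@]2(C)C(=O)O[C@@H]3C[C@H](C)CC[C@H]3C(C)(C)c3ccccc3)[C@H]1CC/C(C)=C/CO
F4 | step 11 | (−)-8-phenylmenthyl 15-(tert-butyldimethylsilyloxy)labda-8(17),13E-dien-19-oate | C=C1CC[C@@H]2[C@](C)(CCC[C@]2(C)C(=O)O[C@@H]3C[C@H](C)CC[C@H]3C(C)(C)c3ccccc3)[C@H]1CC/C(C)=C/CO[Si](C)(C)C(C)(C)C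
F5 | step 11 | 15-(tert-butyldimethylsilyloxy)labda-8(17),13E-dien-19-ol | C=C1CC[C@@H]2[C@](C)(CCC[C@]2(C)CO)[C@H]1CC/C(C)=C/CO[Si](C)(C)C(C)(C)C
F6 | step 2 | (6E)-3-bromo-2,6-dimethyl-9-(2-methyl-1,3-dioxolan-2-yl)non-6-en-2-ol (racemic) | CC(C)(O)C(Br)CC/C(C)=C/CCC1(C)OCCO1
F7 | step 2 | 2-[(3E)-6-(3,3-dimethyloxiran-2-yl)-4-methylhex-3-en-1-yl]-2-methyl-1,3-dioxolane (racemic) | CC1(C)OC1CC/C(C)=C/CCC2(C)OCCO2
F8 | step 2 | (4E)-4-methyl-7-(2-methyl-1,3-dioxolan-2-yl)hept-4-enal | O=CCC/C(C)=C/CCC1(C)OCCO1
F9 | step 2 | ethyl (2E,6E)-2,6-dimethyl-9-(2-methyl-1,3-dioxolan-2-yl)nona-2,6-dienoate | CCOC(=O)/C(C)=C/CC/C(C)=C/CCC1(C)OCCO1
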